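**Strategy**

The pendant ring C (2-hydroxy-3,3,5,5-tetramethyl-4,6-dioxocyclohexenyl; locants primed, C1' on C2) is cut at its two acyl–carbon bonds C1'–C6' and C2'–C3'. The key step exploits the aldol-type array O1–C2–C1'–C2': held as a β-lactone, C2' acylates the enolate of methyl 2,2,4-trimethyl-3-oxopentanoate (C2'–C3'), the resulting alkoxide-protected dianion closes ring C by Dieckmann attack (C1'–C6'), and the C2 alkoxide then displaces methoxide at C8a of ring A, closing the dihydropyran ring B with retention at C2. The precursor is an open-chain β-lactone bearing the O-methylated ring A and the C3/C4 stereocentres, which come from an enamine-catalysed Michael addition.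

Key step: step 7

Assumption: O-trimethylsilylquinidine is taken to deliver the 4S lactone from a branched aldehyde in step 6 (quinine- and quinidine-derived catalysts giving opposite lactone enantiomers); should the sense prove opposite, the pseudoenantiomeric O-trimethylsilylquinine takes its place.

Target configuration read from the SMILES: (2R,3S,4S), ring C on C2 cis to the isopropyl group on C3, isobutyl group on C4 trans to both.

**Route**

Step 1
Reactants: 1 2,2,4,4-tetramethylcyclobutane-1,3-dione
Product: 2 methyl 2,2,4-trimethyl-3-oxopentanoate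
Conditions: NaOMe (cat.), MeOH, reflux
Reagents that add atoms: methanol, CO
Why: Methoxide adds to a carbonyl of the strained, non-enolisable 1,3-dione and the adduct opens by retro-Claisen cleavage to the β-keto ester (alcoholysis of dimethylketene dimer).

Step 2
Reactants: 2 methyl 2,2,4-trimethyl-3-oxopentanoate; 3 acetyl chloride
Product: 4 methyl 2,2,4,4-tetramethyl-3,5-dioxohexanoate
Conditions: LiN(iPr)2, THF, −78 °C; then 3, −78 → 0 °C
Reagents that add atoms: none
Why: The isopropyl methine is the only enolisable position of 2, and its lithium enolate should undergo C-acylation (crossed Claisen-type acylation) to give the 1,3-diketone with a quaternary carbon between the carbonyls.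

Step 3
Reactants: 4 methyl 2,2,4,4-tetramethyl-3,5-dioxohexanoate
Product: 5 syncarpic acid (2,2,4,4-tetramethylcyclohexane-1,3,5-trione)
Conditions: LiN(iPr)2, THF, −78 → 23 °C; 1 M HCl
Reagents that add atoms: none
Why: Dieckmann condensation, in which the methyl ketone enolate attacks the ester in a six-membered closure and the acidic trione enolate makes the closure irreversible; a non-nucleophilic base avoids retro-Claisen loss of the acetyl group.

Step 4
Reactants: 5 syncarpic acid; 6 3-methylbutanal (two molecules are incorporated)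
Product: 8 (3S,4S)-2-hydroxy-6,6,8,8-tetramethyl-4-(2-methylpropyl)-3-(propan-2-yl)-3,4-dihydro-2H-chromene-5,7(6H,8H)-dione (lactol as anomer mixture), via alkylidene trione 7 (not isolated)
Conditions: (R)-2-[diphenyl(trimethylsilyloxy)methyl]pyrrolidine (20 mol %), PhCO2H (20 mol %), 6 (3 equiv), slow addition of 5, CH2Cl2, 0 → 23 °C
Reagents that add atoms: none
Why: Amine-mediated Knoevenagel condensation gives the 1-oxadiene 7, which the (E)-enamine of a second molecule of 6 should intercept in a Michael addition/hemiacetalisation (formal inverse-electron-demand oxa-Diels–Alder reaction); the bulky silyloxydiphenylmethyl group of the (R)-catalyst shields one enamine face and the synclinal open transition state gives the syn adduct, as in the analogous additions to nitroalkenes, which is the 3S,4S-trans lactol.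

Step 5
Reactants: 8 lactol
Product: 9 (2S,3S)-3-(2-methoxy-3,3,5,5-tetramethyl-4,6-dioxocyclohex-1-en-1-yl)-5-methyl-2-(propan-2-yl)hexanal
Conditions: Me3SiCHN2, MeOH/toluene, 0 °C
Reagents that add atoms: trimethylsilyldiazomethane, C[Si](C)(C)C=[N+]=[N-]
Why: Ring–chain tautomerism of the lactol exposes the acidic enol of ring A, which alone is O-methylated by the diazoalkane under neutral conditions (vinylogous acid to vinylogous ester), so the aldehyde is released without epimerisation at its α-carbon and no stereocentre is formed.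

Step 6
Reactants: 9 aldehyde; 3 acetyl chloride
Product: 10 (4S)-4-[(3S,4S)-4-(2-methoxy-3,3,5,5-tetramethyl-4,6-dioxocyclohex-1-en-1-yl)-2,6-dimethylheptan-3-yl]oxetan-2-one
Conditions: O-trimethylsilylquinidine (15 mol %), LiClO4 (1 equiv), iPr2NEt, CH2Cl2/Et2O, −78 °C
Reagents that add atoms: none
Why: Alkaloid/LiClO4-catalysed acyl halide–aldehyde cyclocondensation (ketene–aldehyde [2+2] cycloaddition through the chiral ammonium enolate), in which the catalyst selects the aldehyde face and sets the carbinol carbon as 4S (the future C2) irrespective of the α-stereocentre.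

Step 7
Reactants: 10 β-lactone; 2 methyl 2,2,4-trimethyl-3-oxopentanoate
Product: 13 ericifolione, via Claisen adduct 11 (not isolated), via Dieckmann product 12 (not isolated)
Conditions: 2, LiN(iPr)2, THF, −78 °C; 10, −78 °C; LiN(iPr)2, −78 → 0 °C, then 23 °C; 1 M HCl
Reagents that add atoms: none
Why: The lithium enolate of 2 attacks the strained lactone carbonyl with acyl–oxygen cleavage (Claisen-type acylation; closest precedents are the enolate opening of β-lactones to δ-hydroxy-β-dicarbonyl compounds and the C-acetylation of this same enolate in step 2), which forms C2'–C3' and leaves O1 as a lithium alkoxide on C2. The second portion of base deprotonates C1', the only enolisable position, and because the β-oxygen is an alkoxide this dianion can neither eliminate nor cleave by retro-aldol reaction; it closes ring C by a 6-exo-trig Dieckmann attack on the methyl ester (C1'–C6'), driven by formation of the acidic triketone enolate. On warming, the C2 alkoxide adds to C8a of the vinylogous methyl ester of ring A and expels methoxide (6-endo-trig addition–elimination), which closes ring B. No stereocentre is created: the C2–O1 bond made in step 6 is never broken, so C2 keeps its arrangement (4S in 10 becomes 2R only through a change of substituent priorities) and C3 and C4 are untouched. The step needs C- rather than O-acylation of the hindered enolate (lithium counter-ion in THF, as in step 2) and ring C closure before ring B closure, because a C1' enolate next to a closed O1–C8a bond would expel the ring A enolate; the low temperature at which the carbon enolate cyclises while the chelated alkoxide is still inert towards the hindered C8a should secure this order.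

**Compound list**

1 | 2,2,4,4-tetramethylcyclobutane-1,3-dione | CC1(C)C(=O)C(C)(C)C1=O | starting material
2 | methyl 2,2,4-trimethyl-3-oxopentanoate | COC(=O)C(C)(C)C(=O)C(C)C | intermediate
3 | acetyl chloride | CC(Cl)=O | starting material
4 | methyl 2,2,4,4-tetramethyl-3,5-dioxohexanoate | COC(=O)C(C)(C)C(=O)C(C)(C)C(C)=O | intermediate
5 | syncarpic acid (2,2,4,4-tetramethylcyclohexane-1,3,5-trione) | CC1(C)C(=O)CC(=O)C(C)(C)C1=O | intermediate
6 | 3-methylbutanal | CC(C)CC=O | starting material
7 | 2,2,4,4-tetramethyl-6-(3-methylbutylidene)cyclohexane-1,3,5-trione (not isolated) | CC(C)CC=C1C(=O)C(C)(C)C(=O)C(C)(C)C1=O | intermediate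
8 | (3S,4S)-2-hydroxy-6,6,8,8-tetramethyl-4-(2-methylpropyl)-3-(propan-2-yl)-3,4-dihydro-2H-chromene-5,7(6H,8H)-dione | CC(C)C[C@@H]1C2=C(OC(O)[C@H]1C(C)C)C(C)(C)C(=O)C(C)(C)C2=O | intermediate
9 | (2S,3S)-3-(2-methoxy-3,3,5,5-tetramethyl-4,6-dioxocyclohex-1-en-1-yl)-5-methyl-2-(propan-2-yl)hexanal | COC1=C([C@@H](CC(C)C)[C@@H](C=O)C(C)C)C(=O)C(C)(C)C(=O)C1(C)C | intermediate
10 | (4S)-4-[(3S,4S)-4-(2-methoxy-3,3,5,5-tetramethyl-4,6-dioxocyclohex-1-en-1-yl)-2,6-dimethylheptan-3-yl]oxetan-2-one | COC1=C([C@@H](CC(C)C)[C@@H]([C@@H]2CC(=O)O2)C(C)C)C(=O)C(C)(C)C(=O)C1(C)C | intermediate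
11 | methyl (7S,8S,9S)-7-hydroxy-9-(2-methoxy-3,3,5,5-tetramethyl-4,6-dioxocyclohex-1-en-1-yl)-2,2,4,4,11-pentamethyl-3,5-dioxo-8-(propan-2-yl)dodecanoate (lithium alkoxide in the flask, not isolated) | COC1=C([C@@H](CC(C)C)[C@@H]([C@@H](O)CC(=O)C(C)(C)C(=O)C(C)(C)C(=O)OC)C(C)C)C(=O)C(C)(C)C(=O)C1(C)C | intermediate
12 | 3-hydroxy-2-[(1R,2S,3S)-1-hydroxy-3-(2-methoxy-3,3,5,5-tetramethyl-4,6-dioxocyclohex-1-en-1-yl)-5-methyl-2-(propan-2-yl)hexyl]-4,4,6,6-tetramethylcyclohex-2-ene-1,5-dione (dilithium salt in the flask, not isolated) | COC1=C([C@@H](CC(C)C)[C@@H]([C@@H](O)C2=C(O)C(C)(C)C(=O)C(C)(C)C2=O)C(C)C)C(=O)C(C)(C)C(=O)C1(C)C | intermediate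
13 | ericifolione, (2R,3S,4S)-2-(2-hydroxy-3,3,5,5-tetramethyl-4,6-dioxocyclohex-1-en-1-yl)-6,6,8,8-tetramethyl-4-(2-methylpropyl)-3-(propan-2-yl)-3,4-dihydro-2H-chromene-5,7(6H,8H)-dione | CC(C)C[C@@H]1C2=C(O[C@@H](C3=C(O)C(C)(C)C(=O)C(C)(C)C3=O)[C@H]1C(C)C)C(C)(C)C(=O)C(C)(C)C2=O | target

**Step count**

Total step count: 7. Longest linear sequence: 7 steps (1 → 2 → 4 → 5 → 8 → 9 → 10 → 13); compound 2 enters a second time in step 7.

**Steps most likely to fail**

Step 7. The three anionic events may fall out of order: if the C2 alkoxide attacks C8a before the C1' enolate has closed ring C, the later enolate expels the ring A enolate by β-elimination, and the free alkoxide can also cleave the non-enolisable 1,3-diketone by retro-Claisen attack. The fallback sets out from 10 and returns at 13. The lactone is opened with the lithium enolate of 2 as before, but the aldolate is capped in the flask with Et3SiCl to give the triethylsilyl ether of the Claisen adduct F1. LiN(iPr)2 (THF, −78 → 0 °C) then closes ring C to the silyl-protected hydroxy triketone F2, which is isolated. KN(SiMe3)2 (1 equiv, to form the ring C enolate) followed by anhydrous Bu4N[Ph3SiF2] in THF releases the alkoxide under aprotic basic conditions only after ring C is complete, and this closes ring B to 13.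

Step 6. Facial selectivity may be poor if the α-stereocentre of 9 opposes the catalyst, and the cycloaddition of the doubly branched aldehyde may be slow enough for the ketene to be lost to dimerisation. The fallback sets out from 9 and returns at 10. Roskamp homologation with ethyl diazoacetate and SnCl2 (cat.) in CH2Cl2 gives the β-keto ester F3. Hydrogenation with RuCl2[(R)-BINAP] (H2, EtOH) sets the carbinol centre under catalyst control and gives the (3S)-β-hydroxy ester F4. LiOH (THF/H2O, 0 °C) gives the β-hydroxy acid F5, and PhSO2Cl in pyridine at 0 °C closes the β-lactone by carboxyl activation, with retention at the carbinol carbon, to give 10.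

Step 4. The acceptor 7 may be consumed by conjugate addition of a second molecule of 5, or by tautomerisation to its dienol and self-cycloaddition, before the catalytic enamine intercepts it; turnover of the amine may also be slowed by the acidic trione. The fallback sets out from 5 and 6 and returns at 8, with both partners preformed and used stoichiometrically. Compounds 5 and 6 with piperidine in EtOH give the crystalline Mannich base F6, a storable source of 7. Compound 6 and (2R)-2-(methoxymethyl)pyrrolidine give the chiral enamine F7. Compound 7, freed from F6 with cold dilute HCl and extracted, is added at once to F7 in Et2O at −78 °C to give the cyclic N,O-acetal F8. Hydrolysis of F8 with aqueous acetic acid gives 8 and returns the auxiliary.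

**Further compounds**

F1 | step 7 | methyl (7S,8S,9S)-9-(2-methoxy-3,3,5,5-tetramethyl-4,6-dioxocyclohex-1-en-1-yl)-2,2,4,4,11-pentamethyl-3,5-dioxo-8-(propan-2-yl)-7-[(triethylsilyl)oxy]dodecanoate | COC1=C([C@@H](CC(C)C)[C@@H]([C@@H](O[Si](CC)(CC)CC)CC(=O)C(C)(C)C(=O)C(C)(C)C(=O)OC)C(C)C)C(=O)C(C)(C)C(=O)C1(C)C
F2 | step 7 | 3-hydroxy-2-[(1R,2S,3S)-3-(2-methoxy-3,3,5,5-tetramethyl-4,6-dioxocyclohex-1-en-1-yl)-5-methyl-2-(propan-2-yl)-1-[(triethylsilyl)oxy]hexyl]-4,4,6,6-tetramethylcyclohex-2-ene-1,5-dione | COC1=C([C@@H](CC(C)C)[C@@H]([C@@H](O[Si](CC)(CC)CC)C2=C(O)C(C)(C)C(=O)C(C)(C)C2=O)C(C)C)C(=O)C(C)(C)C(=O)C1(C)C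
F3 | step 6 | ethyl (4S,5S)-5-(2-methoxy-3,3,5,5-tetramethyl-4,6-dioxocyclohex-1-en-1-yl)-7-methyl-3-oxo-4-(propan-2-yl)octanoate | COC1=C([C@@H](CC(C)C)[C@@H](C(=O)CC(=O)OCC)C(C)C)C(=O)C(C)(C)C(=O)C1(C)C
F4 | step 6 | ethyl (3S,4S,5S)-3-hydroxy-5-(2-methoxy-3,3,5,5-tetramethyl-4,6-dioxocyclohex-1-en-1-yl)-7-methyl-4-(propan-2-yl)octanoate | COC1=C([C@@H](CC(C)C)[C@@H]([C@@H](O)CC(=O)OCC)C(C)C)C(=O)C(C)(C)C(=O)C1(C)C
F5 | step 6 | (3S,4S,5S)-3-hydroxy-5-(2-methoxy-3,3,5,5-tetramethyl-4,6-dioxocyclohex-1-en-1-yl)-7-methyl-4-(propan-2-yl)octanoic acid | COC1=C([C@@H](CC(C)C)[C@@H]([C@@H](O)CC(O)=O)C(C)C)C(=O)C(C)(C)C(=O)C1(C)C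
F6 | step 4 | 3-hydroxy-4,4,6,6-tetramethyl-2-[3-methyl-1-(piperidin-1-yl)butyl]cyclohex-2-ene-1,5-dione | CC(C)CC(N1CCCCC1)C1=C(O)C(C)(C)C(=O)C(C)(C)C1=O
F7 | step 4 | (2R)-2-(methoxymethyl)-1-[(1E)-3-methylbut-1-en-1-yl]pyrrolidine | COC[C@H]1CCCN1/C=C/C(C)C
F8 | step 4 | (3S,4S)-2-[(2R)-2-(methoxymethyl)pyrrolidin-1-yl]-6,6,8,8-tetramethyl-4-(2-methylpropyl)-3-(propan-2-yl)-3,4-dihydro-2H-chromene-5,7(6H,8H)-dione | CC(C)C[C@@H]1C2=C(OC(N3CCC[C@@H]3COC)[C@H]1C(C)C)C(C)(C)C(=O)C(C)(C)C2=O
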